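**Retrosynthetic overview**
- Xanthohumol is cut at the acyl C(=O)–CH= bond of the enone into 2,4-dihydroxy-6-methoxy-3-prenylbenzaldehyde and 4-ethynylphenol. They are joined in the last step by a rhodium-catalysed, phenol-directed alkyne hydroacylation that sets the ketone oxidation level and the (E)-olefin in one operation, with no protecting group and no by-product.
- Enabling feature: the free C2′–OH on ring A, ortho to the C1′ carbon that carries the carbonyl. The O–C2′–C1′–C(=O) salicyl unit closes a five-membered O,C-acyl rhodacycle, which allows formyl C–H activation without decarbonylation.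
- The aldehyde comes from the C2v-symmetric 5-methoxy-2-prenylresorcinol core (as its bis-MOM ether), whose two free ring positions are equivalent, so formylation by directed ortho-metalation needs no regiocontrol. The prenyl group is placed earlier by metalation between the two OMOM groups of bis-MOM 5-methoxyresorcinol.
- No ring is formed in the route: ring A is bought as 5-methoxyresorcinol and ring B as 4-ethynylphenol.

Key step: step 5

Assumption: xanthohumol has no stereocentre, so the only stereochemical element to control is the (E)-enone double bond, which is set in step 5.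

**Step 1**
Reactants: 1 5-methoxyresorcinol (5-methoxybenzene-1,3-diol)
Product: 2 1-methoxy-3,5-bis(methoxymethoxy)benzene
Conditions: MOMCl (2.5 equiv), i-Pr2NEt (3 equiv), CH2Cl2, 0 °C → rt
Reagents that add atoms: chloromethyl methyl ether (MOMCl), COCCl
Why: Amine-mediated O-alkylation of both phenols (MOM ether formation) should go cleanly and installs the two acetal groups that later direct the metalations.

**Step 2**
Reactants: 2 1-methoxy-3,5-bis(methoxymethoxy)benzene; 3 prenyl bromide (1-bromo-3-methylbut-2-ene)
Product: 5 5-methoxy-1,3-bis(methoxymethoxy)-2-(3-methylbut-2-en-1-yl)benzene, via aryllithium 4 (not isolated)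
Conditions: n-BuLi (1.1 equiv), THF, 0 °C → rt; then CuBr·SMe2 (10 mol%), 3, −78 °C → rt
Reagents that add atoms: n-butyllithium, [Li]CCCC (its lithium is found only in intermediate 4; the prenyl carbons come from reactant 3)
Why: Directed ortho-metalation should occur at the C–H between the two OMOM groups, which is chelated on both sides by the stronger acetal directing groups (OMOM over OMe), and copper-catalysed SN2 allylation of the aryllithium with prenyl bromide should deliver the linear prenyl group.

**Step 3**
Reactants: 5 5-methoxy-1,3-bis(methoxymethoxy)-2-(3-methylbut-2-en-1-yl)benzene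
Product: 7 6-methoxy-2,4-bis(methoxymethoxy)-3-(3-methylbut-2-en-1-yl)benzaldehyde, via aryllithium 6 (not isolated)
Conditions: n-BuLi (1.2 equiv), TMEDA, THF, −20 → 0 °C; DMF, −78 °C → rt; then H2O
Reagents that add atoms: N,N-dimethylformamide (DMF), CN(C)C=O (gives the formyl C and O); n-butyllithium, [Li]CCCC (its lithium is found only in intermediate 6)
Why: A second directed ortho-metalation at the only remaining type of ring C–H (two positions equivalent by symmetry, each flanked by OMOM and OMe) followed by formylation of the aryllithium with DMF should give the aldehyde, with low temperature and TMEDA favouring ring lithiation over deprotonation of the benzylic/allylic CH2.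

**Step 4**
Reactants: 7 6-methoxy-2,4-bis(methoxymethoxy)-3-(3-methylbut-2-en-1-yl)benzaldehyde
Product: 8 2,4-dihydroxy-6-methoxy-3-(3-methylbut-2-en-1-yl)benzaldehyde
Conditions: HCl (ca. 1 M) in MeOH, rt
Reagents that add atoms: none
Why: Acid-catalysed methanolysis of the MOM acetals (transacetalisation) should free both phenols, and dilute methanolic HCl at room temperature is the standard mild unmasking for prenylated polyphenols that should leave the prenyl olefin and the neighbouring OH groups uncyclised.

**Step 5**
Reactants: 8 2,4-dihydroxy-6-methoxy-3-(3-methylbut-2-en-1-yl)benzaldehyde; 9 4-ethynylphenol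
Product: 10 xanthohumol, (E)-1-[2,4-dihydroxy-6-methoxy-3-(3-methylbut-2-en-1-yl)phenyl]-3-(4-hydroxyphenyl)prop-2-en-1-one
Conditions: [Rh(cod)Cl]2 (2.5 mol%), dppf (5 mol%), Na2CO3 (10 mol%), 1,4-dioxane, 70 °C, freshly purified 9 added slowly; AcOH quench
Reagents that add atoms: none
Why: Carbonate exchanges chloride on Rh(I) for the C2–O phenoxide of 8, and oxidative addition of the adjacent formyl C–H gives a five-membered O,C-chelated acyl(hydrido)rhodium(III) species whose chelate blocks decarbonylation; coordination of 9, syn hydrometalation (H to the aryl-bearing alkyne carbon, Rh to the terminal carbon) and C–C reductive elimination then form the acyl–CH bond and release the 2′-hydroxychalcone by proton exchange with the next molecule of 8, so that all atoms of both partners end in the product. The closest known reaction type is the rhodium/diphosphine-catalysed, hydroxyl-directed intermolecular hydroacylation of alkynes with salicylaldehydes, which gives 2-hydroxyaryl alkenyl ketones. No ring is closed and no stereocentre is formed; the (E) geometry of the new enone follows from delivery of hydride and acyl to the same face of the alkyne, which places the acyl group and the 4-hydroxyphenyl group trans. The step needs linear (terminal-carbon) regioselectivity, chemoselectivity for the alkyne over the prenyl olefin, and survival of the chalcone against oxa-Michael closure to the flavanone; the first should be secured by the unsubstituted alkyne terminus of 9 at the bulky dppf–Rh centre, the second by the trisubstituted nature of the prenyl olefin, which is inert to intermolecular hydroacylation, and the third by using only catalytic carbonate, moderate temperature and an acidic quench. Only the C2–OH of 8 can chelate, so its C4–OH and the phenol of 9 should merely exchange reversibly at rhodium, and slow addition of 9 should hold back alkyne oligomerisation.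

**Compound list**
1 | 5-methoxyresorcinol (5-methoxybenzene-1,3-diol) | COc1cc(O)cc(O)c1 | starting material
2 | 1-methoxy-3,5-bis(methoxymethoxy)benzene | COCOc1cc(OC)cc(OCOC)c1 | intermediate
3 | prenyl bromide (1-bromo-3-methylbut-2-ene) | CC(C)=CCBr | starting material
4 | [4-methoxy-2,6-bis(methoxymethoxy)phenyl]lithium | [Li]c1c(OCOC)cc(OC)cc1OCOC | intermediate
5 | 5-methoxy-1,3-bis(methoxymethoxy)-2-(3-methylbut-2-en-1-yl)benzene | COCOc1cc(OC)cc(OCOC)c1CC=C(C)C | intermediate
6 | [6-methoxy-2,4-bis(methoxymethoxy)-3-(3-methylbut-2-en-1-yl)phenyl]lithium | [Li]c1c(OC)cc(OCOC)c(CC=C(C)C)c1OCOC | intermediate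
7 | 6-methoxy-2,4-bis(methoxymethoxy)-3-(3-methylbut-2-en-1-yl)benzaldehyde | O=Cc1c(OC)cc(OCOC)c(CC=C(C)C)c1OCOC | intermediate
8 | 2,4-dihydroxy-6-methoxy-3-(3-methylbut-2-en-1-yl)benzaldehyde | O=Cc1c(OC)cc(O)c(CC=C(C)C)c1O | intermediate
9 | 4-ethynylphenol | C#Cc1ccc(O)cc1 | starting material
10 | xanthohumol, (E)-1-[2,4-dihydroxy-6-methoxy-3-(3-methylbut-2-en-1-yl)phenyl]-3-(4-hydroxyphenyl)prop-2-en-1-one | COc1cc(O)c(CC=C(C)C)c(O)c1C(=O)/C=C/c1ccc(O)cc1 | target

**Step count and risks**
Total step count: 5. Longest linear sequence: 5 steps (1 → 2 → 5 → 7 → 8 → 10); 3 and 9 are bought.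

Steps most likely to fail, riskiest first:

1. Step 5. Hydride insertion may take the opposite regiochemistry and give the branched 1,1-disubstituted enone, rhodium may oligomerise the arylalkyne, or base may close the product to the flavanone by oxa-Michael addition during the reaction. The fallback forms the same acyl–CH bond by 1,2-addition and sets out from 7 and 9, coming back to the route at 10. Alkyne 9 would be protected (MOMCl, i-Pr2NEt, CH2Cl2) as 1-ethynyl-4-(methoxymethoxy)benzene F1 and deprotonated (n-BuLi, THF, −78 °C) to the lithium acetylide F2. Addition of this to aldehyde 7 should give the racemic propargylic alcohol F3. Trans-hydroalumination with Red-Al (THF, 0 °C → rt) should give the (E)-allylic alcohol F4, and MnO2 (CH2Cl2, rt) should oxidise this doubly activated alcohol to tris-MOM xanthohumol F5. Methanolic HCl as in step 4 should then give 10.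

2. Step 3. n-BuLi may deprotonate the benzylic/allylic CH2 of the prenyl group in competition with the ring C–H, leading to olefin isomerisation or side-chain formylation. The fallback replaces metalation by a phenol-directed electrophilic formylation; it sets out from 5 and comes back at 8, so step 4 is no longer needed. Methanolic HCl (rt) should remove both MOM groups of 5 to give 5-methoxy-2-(3-methylbut-2-en-1-yl)benzene-1,3-diol F6. Magnesium-mediated ortho-formylation (MgCl2, Et3N, paraformaldehyde, MeCN, reflux; Casnati–Skattebøl conditions) should then give 8, because the two free ring positions of F6 are equivalent and each lies ortho to an OH.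

3. Step 2. Metalation may occur partly at the position between OMOM and OMe, eroding regiocontrol, and the allylation may stray into SN2′ or Wurtz-type pathways. The fallback fixes the prenyl position by a sigmatropic sequence instead of metalation; it sets out from prenyl bromide 3 and comes back at 7, bypassing steps 2 and 3. Commercial 2,4,6-trihydroxybenzaldehyde F7 would be protected at the para and one ortho OH (MOMCl 2.1 equiv, i-Pr2NEt, CH2Cl2) to give 2-hydroxy-4,6-bis(methoxymethoxy)benzaldehyde F8. O-Alkylation with 3 (K2CO3, DMF) should give 2,4-bis(methoxymethoxy)-6-[(3-methylbut-2-en-1-yl)oxy]benzaldehyde F9. A para-Claisen (Claisen–Cope) rearrangement in N,N-diethylaniline at about 200 °C should move the prenyl group to the carbon para to that oxygen, which is the position between the two OMOM groups, giving 6-hydroxy-2,4-bis(methoxymethoxy)-3-(3-methylbut-2-en-1-yl)benzaldehyde F10. O-Methylation of the freed phenol (MeI, K2CO3, acetone) should give 7.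

**Further compounds**
F1 | step 5 | 1-ethynyl-4-(methoxymethoxy)benzene | C#Cc1ccc(OCOC)cc1
F2 | step 5 | {[4-(methoxymethoxy)phenyl]ethynyl}lithium | [Li]C#Cc1ccc(OCOC)cc1
F3 | step 5 | rac-1-[6-methoxy-2,4-bis(methoxymethoxy)-3-(3-methylbut-2-en-1-yl)phenyl]-3-[4-(methoxymethoxy)phenyl]prop-2-yn-1-ol | COCOc1ccc(C#CC(O)c2c(OC)cc(OCOC)c(CC=C(C)C)c2OCOC)cc1
F4 | step 5 | rac-(E)-1-[6-methoxy-2,4-bis(methoxymethoxy)-3-(3-methylbut-2-en-1-yl)phenyl]-3-[4-(methoxymethoxy)phenyl]prop-2-en-1-ol | COCOc1ccc(/C=C/C(O)c2c(OC)cc(OCOC)c(CC=C(C)C)c2OCOC)cc1
F5 | step 5 | (E)-1-[6-methoxy-2,4-bis(methoxymethoxy)-3-(3-methylbut-2-en-1-yl)phenyl]-3-[4-(methoxymethoxy)phenyl]prop-2-en-1-one | COCOc1ccc(/C=C/C(=O)c2c(OC)cc(OCOC)c(CC=C(C)C)c2OCOC)cc1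
F6 | step 3 | 5-methoxy-2-(3-methylbut-2-en-1-yl)benzene-1,3-diol | COc1cc(O)c(CC=C(C)C)c(O)c1
F7 | step 2 | 2,4,6-trihydroxybenzaldehyde (commercial input) | O=Cc1c(O)cc(O)cc1O
F8 | step 2 | 2-hydroxy-4,6-bis(methoxymethoxy)benzaldehyde | O=Cc1c(O)cc(OCOC)cc1OCOC
F9 | step 2 | 2,4-bis(methoxymethoxy)-6-[(3-methylbut-2-en-1-yl)oxy]benzaldehyde | O=Cc1c(OCC=C(C)C)cc(OCOC)cc1OCOC
F10 | step 2 | 6-hydroxy-2,4-bis(methoxymethoxy)-3-(3-methylbut-2-en-1-yl)benzaldehyde | O=Cc1c(O)cc(OCOC)c(CC=C(C)C)c1OCOC
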